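**Retrosynthetic overview**

1. Numbering follows the target: side chain C1–C4 with methyl C15 on C4, ring C5–C10, lactone C11–C13 closed on O8, C14 on C10. The plan rests on the cyclohexene C5–C10: taking out C5 leaves the cis-fused cyclopentene γ-lactone C6–C7–C8–C9–C10 / C11–C12–O.
2. Late stage: PMB ethers on O1 and O14 (DDQ), angelate on O6 (mixed anhydride), C13 by Eschenmoser methylenation of the lactone enolate.
3. C4–C5 by Suzuki coupling of the C5 vinyl bromide with a pent-1-en-2-yl boronate from pent-4-yn-1-ol; C4 by catalyst-controlled iridium hydrogenation.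
4. C5 is inserted by dibromocarbene addition across C6=C10 and silver(I)-promoted electrocyclic opening with water capture at C6 (C5–C6, C5–C10, C6–O).
5. The cyclopentene lactone is built with C14 already on C10 from (R)-4-silyloxycyclopentenone (1,2-addition of a PMB-oxymethyl anion, Ireland–Claisen transfer of C11–C12 to C7, desilylative lactonisation), because C14 cannot be attached regioselectively to C10 of the parent bicyclic lactone. Ring order: cyclopentene (purchased), γ-lactone, cyclohexene by expansion.

Key step: step 5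

Remark: compounds 1, 3, 12, 15 and 26 are taken as purchased; O14 and O1 are carried as PMB ethers and O6 as a TBS ether.

**Step 1**
Reactants: 1 (tributylstannyl)methanol
Product: 2 tributyl{[(4-methoxybenzyl)oxy]methyl}stannane
Conditions: NaH, PMBCl, TBAI (cat.), THF/DMF, 0 °C → rt
Reagents that add atoms: 4-methoxybenzyl chloride, COc1ccc(CCl)cc1
Why: Williamson etherification of the sodium alkoxide with the benzylic chloride (SN2); the C–Sn bond is inert to NaH.

**Step 2**
Reactants: 2 tributyl{[(4-methoxybenzyl)oxy]methyl}stannane; 3 (R)-4-(tert-butyldimethylsilyloxy)cyclopent-2-en-1-one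
Product: 6 (1S,4R)-4-(tert-butyldimethylsilyloxy)-1-[(4-methoxybenzyloxy)methyl]cyclopent-2-en-1-yl acetate, via PMB-oxymethyllithium 4 (not isolated), via lithium alkoxide 5 (not isolated)
Conditions: n-BuLi, THF, −78 °C; add 3, −78 °C; then Ac2O, −78 → 0 °C
Reagents that add atoms: acetic anhydride, CC(=O)OC(C)=O
Why: Tin–lithium exchange gives an α-alkoxymethyllithium (hydroxymethyl anion equivalent) that adds 1,2 to the enone on the face anti to the C8 silyloxy group, so the new C10–O bond lies cis to C8–O, and the tertiary alkoxide is acetylated in the flask.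

**Step 3**
Reactants: 6 the tertiary allylic acetate
Product: 9 2-[(1S,5R)-5-(tert-butyldimethylsilyloxy)-3-[(4-methoxybenzyloxy)methyl]cyclopent-2-en-1-yl]acetic acid, via silyl ketene acetal 7 (not isolated), via trimethylsilyl ester 8 (not isolated)
Conditions: LDA, TMSCl/Et3N, THF, −78 → 50 °C; then 1 M aq. HCl, rt
Reagents that add atoms: none
Why: Ireland–Claisen rearrangement: the O-silyl ketene acetal shifts suprafacially through a boat transition state, delivering C11 to C7 on the face that carried the C10–O bond (cis to C8–OTBS), which sets C7 by 1,3-chirality transfer and leaves the alkene at C6=C10 with C14 on C10.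

**Step 4**
Reactants: 9 the cyclopentenylacetic acid
Product: 11 (3aS,6aR)-5-[(4-methoxybenzyloxy)methyl]-3,3a,6,6a-tetrahydro-2H-cyclopenta[b]furan-2-one, via hydroxy acid 10 (not isolated)
Conditions: 48% aq. HF, MeCN, 0 °C → rt
Reagents that add atoms: none
Why: Acidic fluoride cleaves the secondary silyl ether and the cis γ-hydroxy acid lactonises spontaneously (5-exo-trig acyl substitution), while the PMB ether is stable to these conditions.

**Step 5**
Reactants: 11 the cyclopentene lactone; 12 bromoform
Product: 14 (3aS,4S,7aR)-5-bromo-4-hydroxy-6-[(4-methoxybenzyloxy)methyl]-3a,4,7,7a-tetrahydro-1-benzofuran-2(3H)-one (target numbering: 5-Br; 6-OH trans to C7–C11; 14-OPMB), via dibromocyclopropane 13 (not isolated)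
Conditions: CHBr3 (excess), KOtBu, pentane/toluene, −20 → 0 °C; filter, concentrate cold; then AgOTf, acetone/H2O (4:1), 0 °C → rt, dark
Reagents that add atoms: bromoform 12, BrC(Br)Br; water, O
Why: Dibromocarbene (α-elimination from bromoform) adds to the electron-rich trisubstituted C6=C10 alkene in a concerted [2+1] cheletropic step on the convex face, closing the cyclopropane; silver(I) then removes the endo bromide while the C6–C10 σ-bond opens in a disrotatory two-electron electrocyclic step, so the cyclohexene arises by ring expansion with C5 inserted through the C5–C6 and C5–C10 bonds. This is the established dihalocarbene/silver(I) expansion of cyclopentenes to 2-bromocyclohex-2-enols, and if the adduct ionises thermally to the allylic bromide beforehand, silver feeds it into the same 2-bromoallyl cation. The new stereocentre C6 is set when water adds to the cation on the convex face, anti to the C7–C11 bond of the cis-fused lactone, giving the 6,7-trans alcohol with C7 and C8 untouched. The step needs capture at C6 and not at C10: C10 is fully substituted and bears the electron-withdrawing CH2OPMB group, and the C6 carbinol with the tetrasubstituted bromoalkene is the thermodynamic isomer, into which any C10 carbinol should drain by re-ionisation in the acidic silver medium. The face of carbene addition does not matter because both cyclopropane carbons become trigonal in the cation, and the lactone is shielded from the base because bromoform, the stronger acid and in excess, consumes the tert-butoxide.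

**Step 6**
Reactants: 15 pent-4-yn-1-ol
Product: 16 1-methoxy-4-[(pent-4-yn-1-yloxy)methyl]benzene
Conditions: NaH, PMBCl, TBAI (cat.), THF/DMF, 0 °C → rt
Reagents that add atoms: 4-methoxybenzyl chloride, COc1ccc(CCl)cc1
Why: Williamson etherification; NaH deprotonates the alcohol and not the alkyne C–H.

**Step 7**
Reactants: 16 the pentynyl PMB ether
Product: 18 2-{5-[(4-methoxybenzyl)oxy]pent-1-en-2-yl}-4,4,5,5-tetramethyl-1,3,2-dioxaborolane, via alkenylalane 17 (not isolated)
Conditions: Ni(dppp)Cl2 (3 mol %), DIBAL-H, THF, rt; then MeOBpin, 0 → 60 °C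
Reagents that add atoms: 2-methoxy-4,4,5,5-tetramethyl-1,3,2-dioxaborolane, COB1OC(C)(C)C(C)(C)O1
Why: Nickel–dppp-catalysed α-selective (Markovnikov) hydroalumination of the terminal alkyne puts aluminium on the internal carbon, and Al-to-B transmetalation with the borate gives the 1,1-disubstituted alkenyl boronate.

**Step 8**
Reactants: 14 the bromo allylic alcohol; 18 the alkenyl boronate
Product: 19 diene alcohol: 14 with Br replaced by the 5-(PMB-oxy)pent-1-en-2-yl group at C5 (6-OH free)
Conditions: Pd(OAc)2 (5 mol %), SPhos (10 mol %), K3PO4, THF/H2O (10:1), 50 °C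
Reagents that add atoms: none
Why: Suzuki–Miyaura sp2–sp2 coupling, in which the bulky biarylphosphine supports oxidative addition into the tetrasubstituted bromoalkene and transmetalation of the α-branched boronate, while the free allylic alcohol and the lactone tolerate the mild phosphate base.

**Step 9**
Reactants: 19 the diene alcohol
Product: 20 6-O-TBS ether of 19
Conditions: TBSOTf, 2,6-lutidine, CH2Cl2, −78 → 0 °C
Reagents that add atoms: tert-butyldimethylsilyl triflate, CC(C)(C)[Si](C)(C)OS(=O)(=O)C(F)(F)F
Why: Silyl triflate silylation of the hindered secondary alcohol masks the hydroxyl so that it cannot direct the hydrogenation and survives the later amide base.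

**Step 10**
Reactants: 20 the silylated diene
Product: 21 saturated side-chain lactone: C5 bears (S)-CH(CH3)CH2CH2CH2OPMB (4S); 6-OTBS; 14-OPMB; C11 is CH2
Conditions: [Ir(cod)(L*)]BArF (2 mol %; L* = ThrePHOX-type phosphinite–oxazoline, antipode chosen for Re-face delivery at C4), H2 (1–2 bar), CH2Cl2, rt
Reagents that add atoms: none
Why: Iridium–N,P-catalysed asymmetric hydrogenation of the 1,1-disubstituted alkene, in which the catalyst distinguishes the bulky twisted cyclohexenyl group from the n-alkyl chain and delivers H2 to the Re face of C4 (C5 > C3 > C15) to set 4S, the tetrasubstituted C5=C10 alkene being inert to this catalyst class.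

**Step 11**
Reactants: 21 the saturated lactone
Product: 22 C11-(dimethylaminomethyl) lactone (C11 epimers, both converge)
Conditions: LDA, THF, −78 °C; CH2=NMe2+ I−, −78 °C → rt
Reagents that add atoms: Eschenmoser's salt, C=[N+](C)C.[I-]
Why: Mannich reaction of the lactone lithium enolate with the preformed iminium salt; the enolate carries no β-leaving group and the C11 configuration is erased in the next step.

**Step 12**
Reactants: 22 the Mannich base
Product: 24 α-methylene lactone (6-OTBS; 1,14-bis-OPMB), via methiodide 23 (not isolated)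
Conditions: MeI, THF/MeOH, rt; then sat. aq. NaHCO3, CH2Cl2, rt
Reagents that add atoms: none
Why: N-methylation followed by Hofmann-type E1cB loss of trimethylamine from the β-ammonium lactone gives the exocyclic C11=C13 alkene.

**Step 13**
Reactants: 24 the silylated α-methylene lactone
Product: 25 6-hydroxy α-methylene lactone (1,14-bis-O-PMB-6-O-deangeloyl-eriolangin)
Conditions: HF·pyridine, pyridine/THF, 0 °C → rt
Reagents that add atoms: none
Why: Buffered acidic fluoride cleaves the allylic secondary TBS ether, and the PMB ethers and the enoate lactone are stable to it.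

**Step 14**
Reactants: 25 the C6 alcohol; 26 angelic acid
Product: 28 1,14-bis-O-PMB-eriolangin, via mixed anhydride 27 (not isolated)
Conditions: 26, 2,4,6-trichlorobenzoyl chloride, Et3N, toluene, rt; then 25, toluene, 75 °C
Reagents that add atoms: angelic acid 26, C/C=C(/C)C(=O)O
Why: Yamaguchi mixed-anhydride esterification run without DMAP: the alcohol attacks the unhindered angeloyl carbonyl, and leaving out the nucleophilic catalyst avoids addition–elimination isomerisation of the Z ester to tiglate.

**Step 15**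
Reactants: 28 the bis-PMB ether
Product: 29 eriolangin (4S,6S,7R,8R)
Conditions: DDQ, CH2Cl2/pH 7 buffer (10:1), 0 °C
Reagents that add atoms: none
Why: Oxidative PMB cleavage (benzylic hydride abstraction by DDQ, then hydrolysis of the oxocarbenium ion) under neutral conditions frees O1 and O14 and leaves the angelate, the α-methylene lactone and the tetrasubstituted alkene intact.

**Compound list**

1 | (tributylstannyl)methanol | CCCC[Sn](CCCC)(CCCC)CO | starting material
2 | tributyl{[(4-methoxybenzyl)oxy]methyl}stannane | CCCC[Sn](CCCC)(CCCC)COCc1ccc(OC)cc1 | intermediate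
3 | (R)-4-(tert-butyldimethylsilyloxy)cyclopent-2-en-1-one | O=C1C=C[C@H](O[Si](C)(C)C(C)(C)C)C1 | starting material
4 | [(4-methoxybenzyl)oxy]methyllithium | [Li]COCc1ccc(OC)cc1 | intermediate (not isolated)
5 | lithium (1S,4R)-4-(tert-butyldimethylsilyloxy)-1-[(4-methoxybenzyloxy)methyl]cyclopent-2-en-1-olate | [Li]O[C@]1(COCc2ccc(OC)cc2)C=C[C@H](O[Si](C)(C)C(C)(C)C)C1 | intermediate (not isolated)
6 | (1S,4R)-4-(tert-butyldimethylsilyloxy)-1-[(4-methoxybenzyloxy)methyl]cyclopent-2-en-1-yl acetate (OAc cis to OTBS) | CC(=O)O[C@]1(COCc2ccc(OC)cc2)C=C[C@H](O[Si](C)(C)C(C)(C)C)C1 | intermediate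
7 | trimethylsilyl ketene acetal of 6 | C=C(O[Si](C)(C)C)O[C@]1(COCc2ccc(OC)cc2)C=C[C@H](O[Si](C)(C)C(C)(C)C)C1 | intermediate (not isolated)
8 | trimethylsilyl ester of 9 | C[Si](C)(C)OC(=O)C[C@H]1C=C(COCc2ccc(OC)cc2)C[C@H]1O[Si](C)(C)C(C)(C)C | intermediate (not isolated)
9 | 2-[(1S,5R)-5-(tert-butyldimethylsilyloxy)-3-[(4-methoxybenzyloxy)methyl]cyclopent-2-en-1-yl]acetic acid (side chain cis to OTBS) | OC(=O)C[C@H]1C=C(COCc2ccc(OC)cc2)C[C@H]1O[Si](C)(C)C(C)(C)C | intermediate
10 | 2-[(1S,5R)-5-hydroxy-3-[(4-methoxybenzyloxy)methyl]cyclopent-2-en-1-yl]acetic acid | OC(=O)C[C@H]1C=C(COCc2ccc(OC)cc2)C[C@H]1O | intermediate (not isolated)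
11 | (3aS,6aR)-5-[(4-methoxybenzyloxy)methyl]-3,3a,6,6a-tetrahydro-2H-cyclopenta[b]furan-2-one (cis-fused) | C1C(=O)O[C@@H]2CC(COCc3ccc(OC)cc3)=C[C@H]12 | intermediate
12 | bromoform | BrC(Br)Br | starting material
13 | C6/C10 dibromocyclopropane of 11 (CBr2 = C5 on the convex face, anti to the lactone) | O=C1C[C@H]2[C@@H]3C(Br)(Br)[C@]3(COCc4ccc(OC)cc4)C[C@H]2O1 | intermediate (not isolated)
14 | (3aS,4S,7aR)-5-bromo-4-hydroxy-6-[(4-methoxybenzyloxy)methyl]-3a,4,7,7a-tetrahydro-1-benzofuran-2(3H)-one (cis lactone; 6-OH trans to C7–C11) | C1C(=O)O[C@@H]2CC(COCc3ccc(OC)cc3)=C(Br)[C@@H](O)[C@H]12 | intermediate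
15 | pent-4-yn-1-ol | C#CCCCO | starting material
16 | 1-methoxy-4-[(pent-4-yn-1-yloxy)methyl]benzene | C#CCCCOCc1ccc(OC)cc1 | intermediate
17 | diisobutyl{5-[(4-methoxybenzyl)oxy]pent-1-en-2-yl}alumane | C=C(CCCOCc1ccc(OC)cc1)[Al](CC(C)C)CC(C)C | intermediate (not isolated)
18 | 2-{5-[(4-methoxybenzyl)oxy]pent-1-en-2-yl}-4,4,5,5-tetramethyl-1,3,2-dioxaborolane | C=C(CCCOCc1ccc(OC)cc1)B1OC(C)(C)C(C)(C)O1 | intermediate
19 | diene alcohol: 14 with the 5-(PMB-oxy)pent-1-en-2-yl group at C5 in place of Br (6-OH free, trans to C7–C11) | C1C(=O)O[C@@H]2CC(COCc3ccc(OC)cc3)=C(C(=C)CCCOCc3ccc(OC)cc3)[C@@H](O)[C@H]12 | intermediate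
20 | 6-O-TBS ether of 19 | C1C(=O)O[C@@H]2CC(COCc3ccc(OC)cc3)=C(C(=C)CCCOCc3ccc(OC)cc3)[C@@H](O[Si](C)(C)C(C)(C)C)[C@H]12 | intermediate
21 | (4S)-saturated side-chain lactone (6-OTBS; 1,14-bis-OPMB; C11 = CH2) | C1C(=O)O[C@@H]2CC(COCc3ccc(OC)cc3)=C([C@@H](C)CCCOCc3ccc(OC)cc3)[C@@H](O[Si](C)(C)C(C)(C)C)[C@H]12 | intermediate
22 | C11-(dimethylaminomethyl) derivative of 21 (C11 epimers) | CN(C)CC1C(=O)O[C@@H]2CC(COCc3ccc(OC)cc3)=C([C@@H](C)CCCOCc3ccc(OC)cc3)[C@@H](O[Si](C)(C)C(C)(C)C)[C@H]12 | intermediate
23 | trimethylammonium iodide of 22 | C[N+](C)(C)CC1C(=O)O[C@@H]2CC(COCc3ccc(OC)cc3)=C([C@@H](C)CCCOCc3ccc(OC)cc3)[C@@H](O[Si](C)(C)C(C)(C)C)[C@H]12.[I-] | intermediate (not isolated)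
24 | 6-O-TBS-1,14-bis-O-PMB-6-O-deangeloyl-eriolangin (α-methylene lactone) | C=C1C(=O)O[C@@H]2CC(COCc3ccc(OC)cc3)=C([C@@H](C)CCCOCc3ccc(OC)cc3)[C@@H](O[Si](C)(C)C(C)(C)C)[C@H]12 | intermediate
25 | 1,14-bis-O-PMB-6-O-deangeloyl-eriolangin (6-OH free) | C=C1C(=O)O[C@@H]2CC(COCc3ccc(OC)cc3)=C([C@@H](C)CCCOCc3ccc(OC)cc3)[C@@H](O)[C@H]12 | intermediate
26 | angelic acid, (Z)-2-methylbut-2-enoic acid | C/C=C(/C)C(=O)O | starting material
27 | angelic 2,4,6-trichlorobenzoic anhydride | C/C=C(/C)C(=O)OC(=O)c1c(Cl)cc(Cl)cc1Cl | intermediate (not isolated)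
28 | 1,14-bis-O-PMB-eriolangin | C=C1C(=O)O[C@@H]2CC(COCc3ccc(OC)cc3)=C([C@@H](C)CCCOCc3ccc(OC)cc3)[C@@H](OC(=O)/C(C)=C\C)[C@H]12 | intermediate
29 | eriolangin, (4S,6S,7R,8R) in target numbering | C=C1C(=O)O[C@@H]2CC(CO)=C([C@@H](C)CCCO)[C@@H](OC(=O)/C(C)=C\C)[C@H]12 | target

**Step count**

Total: 15 steps. Longest linear sequence: 13 steps (steps 1–5 and 8–15).

**Steps most likely to fail**

Step 5 (key step). Water may be captured kinetically at the tertiary terminus C10 of the bromoallyl cation and not at C6, and tert-butoxide may enolise or open the lactone. Fallback: setting out from 13, the misdirected product, the C10 tertiary carbinol F1, is isolated and treated with catalytic triphenylsilyl perrhenate in ether at −40 → 0 °C. The allyl perrhenate shifts oxygen suprafacially ([3,3]) from C10 to C6 on the same convex face and drains toward the tetrasubstituted alkene, which returns the material to 14.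

Step 10. Facial selection at C4 may be poor if catalyst and substrate are mismatched, and the 1,1-disubstituted alkene may isomerise before it is reduced. Fallback by hydroxyl-directed hydrogenation of a trisubstituted alkene, setting out from 14:
- Purchased pent-3-yn-1-ol is converted to the pent-3-ynyl PMB ether F2 (NaH, PMBCl).
- Hydrozirconation (Cp2Zr(H)Cl) and iodinolysis give the (E)-vinyl iodide F3, and Miyaura borylation (B2pin2, KOAc, PdCl2(dppf)) gives the pinacol boronate F4.
- Coupling of F4 with 14 under the step 8 conditions gives the (E)-diene alcohol F5.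
- Crabtree's catalyst, [Ir(cod)(PCy3)(py)]PF6 with H2 in CH2Cl2, binds the free C6 hydroxyl and delivers hydrogen to the C4=C3 alkene held on the hydroxyl face. With C3 on that face and C15 away from it, this corresponds to 4S and gives the saturated alcohol F6.
- Silylation as in step 9 returns the material to 21.

Step 14. The angeloyl group may isomerise from Z to E during acylation, and the hindered C6 alcohol may acylate slowly. Fallback that builds the Z alkene on the ester, setting out from 22 with the methylene still masked as the Mannich base: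
- HF·pyridine gives the amino alcohol F7.
- DCC/DMAP esterification with 2-[bis(2,2,2-trifluoroethoxy)phosphoryl]propanoic acid gives the phosphonopropionate F8.
- Still–Gennari olefination (KHMDS, 18-crown-6, acetaldehyde, THF, −78 °C) gives the angelate amine F9 with Z geometry.
- MeI gives the methiodide F10, and bicarbonate eliminates trimethylamine to return the material to 28.

**Further compounds**

F1 | step 5 | C10 tertiary carbinol: 5-bromo-10-hydroxy-5(6)-ene lactone, 10-OH on the convex face, 14-OPMB | C1C(=O)O[C@@H]2C[C@](O)(COCc3ccc(OC)cc3)C(Br)=C[C@H]12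
F2 | step 10 | 1-methoxy-4-[(pent-3-yn-1-yloxy)methyl]benzene | CC#CCCOCc1ccc(OC)cc1
F3 | step 10 | (E)-1-{[(4-iodopent-3-en-1-yl)oxy]methyl}-4-methoxybenzene | C/C(I)=C\CCOCc1ccc(OC)cc1
F4 | step 10 | pinacol boronate from F3 (boron at C4, methyl cis to the chain) | C/C(=C\CCOCc1ccc(OC)cc1)B1OC(C)(C)C(C)(C)O1
F5 | step 10 | (E)-diene alcohol: 14 with the (E)-5-(PMB-oxy)pent-2-en-2-yl group at C5 in place of Br | C1C(=O)O[C@@H]2CC(COCc3ccc(OC)cc3)=C(/C(C)=C/CCOCc3ccc(OC)cc3)[C@@H](O)[C@H]12
F6 | step 10 | (4S)-saturated side-chain lactone with free 6-OH (desilyl 21) | C1C(=O)O[C@@H]2CC(COCc3ccc(OC)cc3)=C([C@@H](C)CCCOCc3ccc(OC)cc3)[C@@H](O)[C@H]12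
F7 | step 14 | amino alcohol: 6-O-desilyl 22 | CN(C)CC1C(=O)O[C@@H]2CC(COCc3ccc(OC)cc3)=C([C@@H](C)CCCOCc3ccc(OC)cc3)[C@@H](O)[C@H]12
F8 | step 14 | 6-O-{2-[bis(2,2,2-trifluoroethoxy)phosphoryl]propanoyl} ester of F7 | CN(C)CC1C(=O)O[C@@H]2CC(COCc3ccc(OC)cc3)=C([C@@H](C)CCCOCc3ccc(OC)cc3)[C@@H](OC(=O)C(C)P(=O)(OCC(F)(F)F)OCC(F)(F)F)[C@H]12
F9 | step 14 | 6-O-angeloyl Mannich base | CN(C)CC1C(=O)O[C@@H]2CC(COCc3ccc(OC)cc3)=C([C@@H](C)CCCOCc3ccc(OC)cc3)[C@@H](OC(=O)/C(C)=C\C)[C@H]12
F10 | step 14 | trimethylammonium iodide of F9 | C[N+](C)(C)CC1C(=O)O[C@@H]2CC(COCc3ccc(OC)cc3)=C([C@@H](C)CCCOCc3ccc(OC)cc3)[C@@H](OC(=O)/C(C)=C\C)[C@H]12.[I-]
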